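The readings stem from a simulated flask on assumed constants; the scatter is artificial.

- In the small charge, the winter run, the readings stand level from 1.33 min on: target averages 57.5% of the charge and starting material 11.5%, and I count what remains as isomer of the product.

| flask | starting material | remark | time |
|---|---|---|---|
| autumn | 0.25 M | the very flask that is asked about, followed so far |  |
| winter | 0.12 M | run made earlier |  |
| flask | 0.25 M |  | 8.0 min |

- autumn (time / min: starting material / %, target / %): 0.500: 13, 63; 1.00: 8, 68; 1.50: 5, 75; 2.50: 5, 73; 3.00: 6, 79; 4.00: 10, 81
- winter (time / min: starting material / %, target / %): 0.417: 11, 54; 1.33: 11, 57; 2.50: 11, 58; 3.00: 13, 57; 5.00: 11, 59; 6.00: 11, 57; 8.00: 12, 57

(each reading ± 1.5 percentage points)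

- what has gone from starting material into another species counts as reacted, even if it can come back
- a reading or a percentage of target counts all its forms, free or not
- the reaction counts as stopped when no species that holds the starting material changes by six tenths of a point or more over the second half of the time

- the state of affairs at 8.0 min: stopped, and by what, or still going (all of the starting material has reacted / forward and back rates have come level / it is still moving)
- share of the starting material used up at 8.0 min
- target at 8.0 min, in percent of the starting material charged
- isomer of the product at 8.0 min, in percent of the starting material charged

- Where every step is first order each way, the charge cancels from forward and back rates, so the shares at balance do not depend on it. From the winter run I therefore keep one reading: non-target per dissolved target, 0.739.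
- The autumn flask breaks this: from 1.50 min on its target averages 77.0%, more than in the winter run. Readings count every form of target, so I suppose that target leaves solution as crystals while the solution keeps its ratio.
- Dividing the autumn non-target share by that ratio gives my ceiling, a reading from scattered values, the largest fraction of the charge that stays dissolved as target (the solubility limit): 31.1%. With the dissolved concentration held fixed, this fraction scales inversely with the charge. For the winter run it becomes 64.8%, above that run's target, so I expect no crystals there.
- My reckoning for the flask at 8.0 min: target 77.0%, and the non-target share divides as in winter, giving starting material 6.22%, so 93.8% used up, and 16.8% by difference for the isomer of the product.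
- Working in powers of ten: target's gap to 77.0% shrinks from 14 percentage points to 9 points between the first two readings, a power of ten per 2.61 min. If it keeps that pace, that leaves 0.64 points at 4.00 min, right at the mark of 0.6. This is a close call from readings scattered by 1.5 points, but I commit to forward and back rates having come level.
- The forecast says it is still moving, with 93% used up, target 85% and isomer of the product 8%, on the grounds that the isomer is “still dropping several points per minute”.
- In the flask forward and back rates have come level, with 93.1% used up, target 76.4% and isomer of the product 14.5%. Crystals stand at 43.6% after 8.00 min, counted inside that target. Taking my ceiling from this target leaves 45.3% for crystals.

    starting material ⇌ isomer of the product (K = 2.10, k = 0.0524 /s)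
    starting material ⇌ dormant form (K = 0.310, k = 1.04 /s)
    starting material ⇌ target (K = 4.75, k = 0.114 /s)
    crystals ⇌ target, rate k4*(cs4 - [target]) while solid is left; crystals form when [target] > cs4 (solubility = 0.0820 M, k = 1.55 /s)

- For a neighbour charged with 0.062 M, the ceiling becomes 125% of its own charge, above the winter target, so I expect no crystals and target near 57.5%. That neighbour gives target 58.2% and crystals 0%.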